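In the grey run the substrate falls steadily, and if we find what stays nearly constant in that fall, we can freeze it and carry it to the new flasks, birch and cedar.

the same everywhere: gas 200 mM (held)
- violet: substrate 0.55 M; temperature 10 °C; run made earlier
- grey: substrate 0.83 M; temperature 29 °C; run made earlier
- birch: substrate 1.1 M; temperature 25 °C; time 6.0 h
- cedar: substrate 1.1 M; temperature 33 °C; time 6.0 h

| run | time / h | target / % | isomer of the product / % | substrate / % | intermediate / % |
|---|---|---|---|---|---|
| violet | 2.00 | 0 | 0.2 | 93.6 | 4.6 |
| violet | 4.00 | 1.5 | 1.0 | 83.7 | 11.6 |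
| violet | 5.00 | 2.9 | 1.5 | 80.1 | 13.6 |
| violet | 8.00 | 7.8 | 3.7 | 67.7 | 19.7 |
| grey | 0.417 | 0.5 | 0 | 96.0 | 1.8 |
| grey | 1.33 | 3.9 | 2.7 | 80.5 | 8.6 |
| grey | 2.50 | 9.6 | 7.4 | 62.8 | 11.9 |
| grey | 4.00 | 15.2 | 16.7 | 44.6 | 12.6 |

(each reading ± 0.5 percentage points)

- at the start none of the gas is in solution

- which of these there is most of at the end, counted by the substrate in it, birch (substrate / isomer of the product / intermediate / target)
- which of these there is most of at the end, counted by the substrate in it, cedar (substrate / isomer of the product / intermediate / target)
- how much there is at the end of the one of these that leads, in percent of the substrate charged: birch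
- how much there is at the end of the one of these that leads, in percent of the substrate charged: cedar

We have two candidates for that constant, so we have two ways to the substrate left in birch. The first freezes the percent lost per hour, the log slope. From first to last reading it is 0.0540 h⁻¹ in violet and 0.214 h⁻¹ in grey, which gives an apparent activation energy of 51.6 kJ mol⁻¹, a value read from two runs that differ in loading as well as in temperature. The Arrhenius line then carries it to 0.162 h⁻¹ for birch, our frozen log slope, a pseudo-first-order constant, and to 0.280 h⁻¹ for cedar. Grey's first reading implies a delay of 0.226 h, so birch should keep 39.1% and cedar 19.9%.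

The second way freezes the molar loss per hour instead. The same line through the two runs gives 0.0863 M h⁻¹ for birch, which would keep 54.7%.

The two part by 16 percentage points, so one cheats, and grey shows which. From its early to its late readings the log slope rises from 0.193 h⁻¹ to 0.228 h⁻¹, while the molar loss falls from 0.141 M h⁻¹ to 0.101 M h⁻¹, a larger move. We therefore keep the log slope, knowing that it still climbs and that the runs change loading and temperature together.

Grey's last reading stands at 44.6% substrate, and the next species read there is the isomer of the product at 16.7%, so with 39.1% reckoned for birch we expect substrate to lead in birch. Cedar's reckoned substrate lies lower than birch's, and we look to the isomer of the product there, but we put no number on it.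

The forecast names substrate for birch at 38% and isomer of the product for cedar at 38%, with these grounds: “Target growth slows while the isomer accelerates”. Its figure for birch lies below our 39.1%, and its figure for cedar is one we did not reckon.

Birch ends with substrate leading at 39.4%, against our 39.1%; cedar ends with isomer of the product leading at 35.4%, its substrate at 19.8% against our 19.9%.

    intermediate ⇌ isomer of the product (K = 91.0, k = 0.290 h⁻¹, Ea = 93.0 kJ mol⁻¹, ΔH = 25.0 kJ mol⁻¹)
    intermediate ⇌ target (K = 1.50, k = 0.650 h⁻¹, Ea = 88.0 kJ mol⁻¹, ΔH = 2.00 kJ mol⁻¹)
    2 substrate → homo dimer A (k = 0.0170 M⁻¹ h⁻¹, Ea = 84.0 kJ mol⁻¹)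
    substrate + reagent → intermediate + by-product (k = 1.60 M⁻¹ h⁻¹, Ea = 79.0 kJ mol⁻¹)
    2 substrate → homo dimer B (k = 8.40 × 10⁻⁴ M⁻¹ h⁻¹, Ea = 98.0 kJ mol⁻¹)
    gas ⇌ reagent, rate k6*(csat - [reagent]) (kL = 0.900 h⁻¹)
    (constants at 25 °C)

Birch read at 15 h tests the frozen slope further along. Between 6.0 h and 15 h its substrate falls with a log slope of 0.240 h⁻¹, and 0.162 h⁻¹ reckons 9.13% left, but the birch flask holds 4.5%.

(The earlier runs and the new flask stem from a simulated flask with constants of no real substance; scatter was added.)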